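The readings were computed for substances that don't exist, and the scatter is random.

- A small charge of Qa, 0.500 equiv, opened my ledger for Eb, the limiting reagent of the flask, since Qa and Ty together came to 1.10 equiv for each Eb.

| flask | Eb | Qa | Ty | remark | time |
|---|---|---|---|---|---|
| east | 0.050 M | 0.50 equiv | 0.40 equiv | run made earlier |  |
| west | 0.050 M | 0.50 equiv | 0.90 equiv | run made earlier |  |
| flask | 0.050 M | 0.500 equiv | 0.600 equiv |  | 5.0 min |

- east (time / min: EbXa / %, EbQa / %, Eb / %): 0.250: 4, 33, 63; 0.417: 12, 42, 52; 0.667: 13, 46, 39; 1.00: 14, 45, 33; 2.00: 19, 49, 24; 3.00: 22, 48, 15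
- west (time / min: EbXa / %, EbQa / %, Eb / %): 0.500: 10, 43, 46; 1.00: 18, 49, 32; 1.50: 25, 49, 22; 2.00: 24, 48, 15; 2.50: 30, 49, 13; 3.00: 27, 50, 8

(scatter of a reading: 1.5 percentage points)

- how much EbXa there is at 5.0 min, in percent of the Eb charged
- how much EbQa there is at 5.0 min, in percent of the Eb charged

- given per volume of solution although it is solid: Ty
- at the start none of Ty is in solution
- a reading or a percentage of EbXa counts all its forms, free or not

- First entry, EbQa: at 3.00 min it read 48% in the east run and 50% in the west run, with Ty at 0.40 equiv and 0.90 equiv, so I booked 50% for the flask.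
- Second entry, Eb left: from 1.00 min on I read Eb as a first-order decay, 0.394 /min in east and 0.693 /min in west.
- Placing the flask between them by its Ty gave 0.514 /min, which counted 2.97 half-lives from 1.00 min up to 5.0 min; starting from the 33% that the east run read at 1.00 min, I reckoned 4.23% of Eb left in the flask.
- Third entry: the rest, 45.8%, I booked to the Ty way, and that was less than the 0.600 equiv of Ty charged.
- But the books did not close on EbXa: at 3.00 min the same entry, reckoned from each run's own readings, held 59.5% as EbXa in east and 64.3% in west.
- Pooled, these readings gave the kept share, the EbXa found per Eb lost beyond EbQa and Eb left: 62.0%.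
- So I booked 28.4% of EbXa for the flask and 17.4% as unseen.
- The forecast gave 27% of EbXa and 49% of EbQa, with the words “roughly 60% of the Ty-route loss appears as EbXa, or EbXa is being consumed further”; my EbXa stood 1.4 percentage points higher.
- The flask gave 29.2% of EbXa and 49.8% of EbQa.

    Eb + Xa → EbXa (k = 0.577 /M/s)
    Eb + Qa → EbQa (k = 1.88 /M/s)
    EbXa ⇌ Jy (K = 0.549, k = 0.0101 /s)
    Qa + EbXa ⇌ QaEbXa, settled at all times (K = 13.1 /M)
    Ty ⇌ Xa, rate k5*(cs5 - [Xa]) while solid is left; crystals form when [Xa] > cs5 (solubility = 19.0 mM, k = 0.0875 /s)

- EbXa and Jy relaxed into each other with a half-life, both ways together, of 0.405 min, short against the 5.0 min of the flask, and at 5.00 min Jy stood at 15.3% in the flask. On the flask's own ledger, with 5.74% of Eb left, the kept share gave 27.6% of EbXa against 29.2%. In the neighbour flask with 0.300 equiv of Qa, EbQa ended at 30.0% and Eb at 16.2%, so the share gave 33.4%, and that flask held 35.2% of EbXa.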